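**Retrosynthetic overview**

- The core is numbered as 7-oxabicyclo[4.1.0]hept-3-ene: C1/C6 are the oxirane carbons (O7), C2 the carbinol, C3=C4(N) the enamide, C5 the ketone. Late disconnections are acid to methyl ester and C2–OH to C2–OSiMe3.
- Key disconnection: C2–C3 and C5–C6 are made in one [3+3] anion-relay annulation. Fragment A (C3–C4–C5) is a 3-sulfonylalanine already N-acylated with the whole side chain and used as its trilithio salt. Fragment B (C2–C1–C6) is a cis-β-silyl-α,β-epoxy ketone carrying the ester chain.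
- Enabling feature: the C2 oxygen and C6 are 1,3 across C1 and lie on the same side of the cis-fused oxirane (O7–C1–C6), so an alkoxide born at C2 can take silicon from C6 through a five-membered O–C2–C1–C6–Si array. In addition, C3(H)=C4(N)–C5(=O) is a dehydroalanine unit: C3 can act as a sulfonyl carbanion and C5 as a carboxylate.
- Order of ring formation: the oxirane first (in fragment B, absolute configuration from an asymmetric transfer hydrogenation relayed by a directed epoxidation), the six-membered carbocycle second (key step).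
- Side chain: meso-2,4-dimethylglutaric anhydride, lipase desymmetrisation, two Wittig olefinations.

Key step: step 16

Remark on the chemistry: the lipase in step 2 is assumed to acylate the hydroxymethyl group on the S carbon of the meso diol, as Pseudomonas lipases usually do with 2-methyl-branched primary alcohols; the alanine stereocentre of 10 is sacrificial.

**Route**

Step 1
Reactants: 1 meso-2,4-dimethylglutaric anhydride
Product: 2 meso-(2R,4S)-2,4-dimethylpentane-1,5-diol
Conditions: LiAlH4, THF, 0 °C to reflux; aqueous NaOH work-up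
Reagents that add atoms: none
Why: Hydride reduction of a cyclic anhydride to the diol (LiAlH4 reduction) does not touch the two methyl-bearing carbons, so the meso relationship of 1 is carried into 2.

Step 2
Reactants: 2 meso-(2R,4S)-2,4-dimethylpentane-1,5-diol
Product: 3 (2S,4R)-5-hydroxy-2,4-dimethylpentyl acetate
Conditions: lipase from Pseudomonas fluorescens (Amano AK), vinyl acetate, THF, rt
Reagents that add atoms: vinyl acetate, C=COC(C)=O
Why: Lipase-catalysed transesterification with an enol ester (enzymatic desymmetrisation of a meso diol) should acetylate only the hydroxymethyl group on the S carbon, which converts the meso compound into one enantiomer and so fixes both side-chain stereocentres.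

Step 3
Reactants: 3 (2S,4R)-5-hydroxy-2,4-dimethylpentyl acetate
Product: 4 (2S,4R)-2,4-dimethyl-5-oxopentyl acetate
Conditions: Dess–Martin periodinane, pyridine, CH2Cl2, 0 °C to rt
Reagents that add atoms: none
Why: Dess–Martin oxidation gives the aldehyde under buffered, non-basic conditions that should not epimerise the α-stereocentre.

Step 4
Reactants: 4 (2S,4R)-2,4-dimethyl-5-oxopentyl acetate
Product: 5 (2S,4R)-2,4,6-trimethylhept-5-en-1-yl acetate
Conditions: i-PrPPh3I, n-BuLi, THF, 0 °C; then 4, −78 to 0 °C
Reagents that add atoms: isopropyltriphenylphosphonium iodide, CC(C)[P+](c1ccccc1)(c1ccccc1)c1ccccc1.[I-]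
Why: Wittig olefination with the non-stabilised isopropylidene ylide should give the trisubstituted alkene (no alkene geometry to control), and low temperature with only a slight excess of ylide limits α-epimerisation and attack on the acetate.

Step 5
Reactants: 5 (2S,4R)-2,4,6-trimethylhept-5-en-1-yl acetate
Product: 6 (2S,4R)-2,4,6-trimethylhept-5-en-1-ol
Conditions: K2CO3 (cat.), MeOH, rt
Reagents that add atoms: none
Why: Base-catalysed transesterification (methanolysis of the acetate) frees the primary alcohol without touching the stereocentres or the alkene.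

Step 6
Reactants: 6 (2S,4R)-2,4,6-trimethylhept-5-en-1-ol
Product: 7 (2S,4R)-2,4,6-trimethylhept-5-enal
Conditions: Dess–Martin periodinane, pyridine, CH2Cl2, 0 °C to rt; used at once
Reagents that add atoms: none
Why: Dess–Martin oxidation should again give the α-branched aldehyde without epimerisation.

Step 7
Reactants: 7 (2S,4R)-2,4,6-trimethylhept-5-enal
Product: 8 methyl (2E,4S,6R)-4,6,8-trimethylnona-2,7-dienoate
Conditions: Ph3P=CHCO2Me, CH2Cl2, rt
Reagents that add atoms: methyl (triphenylphosphoranylidene)acetate, COC(=O)C=P(c1ccccc1)(c1ccccc1)c1ccccc1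
Why: Wittig reaction with a stabilised ylide should give the E-enoate selectively under neutral conditions that spare the α-stereocentre of 7.

Step 8
Reactants: 8 methyl (2E,4S,6R)-4,6,8-trimethylnona-2,7-dienoate
Product: 9 (2E,4S,6R)-4,6,8-trimethylnona-2,7-dienoic acid
Conditions: LiOH, THF/MeOH/H2O, rt; then dilute HCl
Reagents that add atoms: lithium hydroxide, [Li+].[OH-]
Why: Saponification (ester hydrolysis by hydroxide) gives the acid, and the γ-stereocentre is not acidic enough to be affected under these conditions.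

Step 9
Reactants: 10 S-phenyl-L-cysteine
Product: 11 (2R)-2-amino-3-(benzenesulfonyl)propanoic acid
Conditions: H2O2 (30 %), Na2WO4 (cat.), AcOH/H2O, rt
Reagents that add atoms: hydrogen peroxide, OO
Why: Tungstate-catalysed peroxide oxidation of the sulfide to the sulfone runs through the sulfoxide while the protonated amine is inert to the oxidant, and the stereocentre is not involved.

Step 10
Reactants: 9 (2E,4S,6R)-4,6,8-trimethylnona-2,7-dienoic acid, 11 (2R)-2-amino-3-(benzenesulfonyl)propanoic acid
Product: 13 (2R)-3-(benzenesulfonyl)-2-{[(2E,4S,6R)-4,6,8-trimethylnona-2,7-dienoyl]amino}propanoic acid, via mixed anhydride 12 (not isolated)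
Conditions: i-BuOCOCl, N-methylmorpholine, THF, −15 °C; then 11, N-methylmorpholine, DMF/H2O, 0 °C to rt; acidic work-up
Reagents that add atoms: none
Why: Amide formation through a mixed carbonic anhydride (Schotten–Baumann-type acylation of an amino acid salt) should occur at the acyl carbonyl, and because 11 reacts as its carboxylate the α-hydrogen is not acidic and benzenesulfinate is not eliminated.

Step 11
Reactants: 14 methyl 6-chloro-6-oxohexanoate, 15 bis(trimethylsilyl)acetylene
Product: 16 methyl 6-oxo-8-(trimethylsilyl)oct-7-ynoate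
Conditions: AlCl3, CH2Cl2, 0 °C
Reagents that add atoms: none
Why: Friedel–Crafts-type acylation of bis(trimethylsilyl)acetylene (electrophilic ipso-substitution of one silyl group) gives the silyl ynone, the second silyl group being deactivated by the new carbonyl.

Step 12
Reactants: 16 methyl 6-oxo-8-(trimethylsilyl)oct-7-ynoate
Product: 17 methyl (6S)-6-hydroxy-8-(trimethylsilyl)oct-7-ynoate
Conditions: RuCl[(S,S)-TsDPEN](p-cymene) (cat.), i-PrOH, rt
Reagents that add atoms: none
Why: Noyori asymmetric transfer hydrogenation of an alkynyl ketone, in which the (S,S)-TsDPEN ligand should deliver hydride to the face that gives the S carbinol (the alkynyl group taking the place of the aryl group in the usual model).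

Step 13
Reactants: 17 methyl (6S)-6-hydroxy-8-(trimethylsilyl)oct-7-ynoate
Product: 18 methyl (6S,7Z)-6-hydroxy-8-(trimethylsilyl)oct-7-enoate
Conditions: H2 (1 atm), nickel boride Ni2B from Ni(OAc)2 and NaBH4, ethylenediamine, EtOH, rt
Reagents that add atoms: none
Why: Syn semi-hydrogenation of the alkyne on the amine-poisoned Ni2B surface (P-2 nickel reduction) should stop at the Z-alkenylsilane, which places silicon cis to the carbinol carbon.

Step 14
Reactants: 18 methyl (6S,7Z)-6-hydroxy-8-(trimethylsilyl)oct-7-enoate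
Product: 19 methyl (6S)-6-hydroxy-6-[(2R,3S)-3-(trimethylsilyl)oxiran-2-yl]hexanoate
Conditions: mCPBA, Na2HPO4, CH2Cl2, 0 °C
Reagents that add atoms: 3-chloroperbenzoic acid (mCPBA), OOC(=O)c1cccc(Cl)c1
Why: Hydroxyl-directed peracid epoxidation (Henbest epoxidation) of a Z-allylic alcohol, in which allylic 1,3-strain holds the carbinol hydrogen in the alkene plane so that the peracid is delivered from the hydroxyl face to give the threo epoxy alcohol, setting both oxirane carbons (2R,3S) with silicon cis to the chain.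

Step 15
Reactants: 19 methyl (6S)-6-hydroxy-6-[(2R,3S)-3-(trimethylsilyl)oxiran-2-yl]hexanoate
Product: 20 methyl 6-oxo-6-[(2R,3S)-3-(trimethylsilyl)oxiran-2-yl]hexanoate
Conditions: Dess–Martin periodinane, pyridine, CH2Cl2, 0 °C to rt
Reagents that add atoms: none
Why: Dess–Martin oxidation removes the now redundant carbinol stereocentre and gives the epoxy ketone under neutral conditions that should neither open nor epimerise the epoxysilane.

Step 16
Reactants: 13 (2R)-3-(benzenesulfonyl)-2-{[(2E,4S,6R)-4,6,8-trimethylnona-2,7-dienoyl]amino}propanoic acid, 20 methyl 6-oxo-6-[(2R,3S)-3-(trimethylsilyl)oxiran-2-yl]hexanoate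
Product: 25 methyl 5-[(1S,2S,6R)-5-oxo-4-{[(2E,4S,6R)-4,6,8-trimethylnona-2,7-dienoyl]amino}-2-[(trimethylsilyl)oxy]-7-oxabicyclo[4.1.0]hept-3-en-2-yl]pentanoate, via trilithio salt 21 (not isolated), via lithium alkoxide 22 (not isolated), via oxiranyllithium 23 (not isolated), via sulfonyl ketone 24 (not isolated)
Conditions: n-BuLi (3.0 equiv), THF, −78 °C; 20, −78 °C; HMPA, −78 to −30 °C; AcOH; then DBU, CH2Cl2, 0 °C
Reagents that add atoms: none
Why: Proposed new method: n-BuLi turns 13 into the carboxylate/amidate/α-sulfonyl carbanion 21, which adds to the ketone of 20 (bond C2–C3), the lithium alkoxide 22 then pulls the trimethylsilyl group from the cis oxirane carbon through a five-membered O–C2–C1–C6–Si array (1,4-Brook shift, set off by HMPA), and the oxiranyllithium 23 thus unmasked adds to the lithium carboxylate (bond C5–C6) to give after protonation the β-sulfonyl ketone 24, from which DBU expels benzenesulfinate (E1cB) to create the C3=C4 enamide bond. The closest known reaction types are the addition of dilithiated 3-sulfonylpropanoic acids (β-acylvinyl anion equivalents) to ketones, Brook-shift anion relay annulations, the formation of oxiranyl anions from epoxysilanes or epoxystannanes, and the Parham cycliacylation of organolithiums onto lithium carboxylates; their union and the 1,4-silyl shift from an oxirane carbon are new. The six-membered carbocycle is closed by 6-exo-trig attack of the C6 carbanion on the carboxylate carbon C5. The new stereocentre C2 is controlled by lithium chelation between the ketone oxygen and the oxirane oxygen of 20 (Cram cyclic model, attack on the face away from the silyl-bearing oxirane carbon), which puts the C2–O bond trans to the oxirane oxygen in the ring, C6 keeps its configuration because the oxiranyllithium does not invert at low temperature and only the cis carbanion can reach C5, C1 is not touched, and the centres at C3 and C4 of 24 are erased by the elimination. The step needs C-acylation to win over lactonisation and carbanion formation to win over β-elimination: the silyl shift caps the C2 alkoxide, a carboxylate offers it no leaving group, and with the carboxylate and amidate in place the α-hydrogen of 21 is not acidic while the sulfonyl group still leaves readily once C5 has become a ketone.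

Step 17
Reactants: 25 methyl 5-[(1S,2S,6R)-5-oxo-4-{[(2E,4S,6R)-4,6,8-trimethylnona-2,7-dienoyl]amino}-2-[(trimethylsilyl)oxy]-7-oxabicyclo[4.1.0]hept-3-en-2-yl]pentanoate
Product: 26 methyl 5-[(1S,2S,6R)-2-hydroxy-5-oxo-4-{[(2E,4S,6R)-4,6,8-trimethylnona-2,7-dienoyl]amino}-7-oxabicyclo[4.1.0]hept-3-en-2-yl]pentanoate
Conditions: AcOH/THF/H2O (3:1:1), 0 °C to rt
Reagents that add atoms: none
Why: Mild acid-catalysed hydrolysis of a trimethylsilyl ether (solvolysis at silicon) frees the tertiary alcohol without ionising the C2–O bond or opening the epoxy ketone.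

Step 18
Reactants: 26 methyl 5-[(1S,2S,6R)-2-hydroxy-5-oxo-4-{[(2E,4S,6R)-4,6,8-trimethylnona-2,7-dienoyl]amino}-7-oxabicyclo[4.1.0]hept-3-en-2-yl]pentanoate
Product: 27 5-[(1S,2S,6R)-2-hydroxy-5-oxo-4-{[(2E,4S,6R)-4,6,8-trimethylnona-2,7-dienoyl]amino}-7-oxabicyclo[4.1.0]hept-3-en-2-yl]pentanoic acid
Conditions: pig liver esterase, pH 7.2 phosphate buffer/acetone (9:1), rt
Reagents that add atoms: water, O
Why: Enzymatic ester hydrolysis (pig liver esterase) at neutral pH should cleave the unhindered methyl ester at the chain end while the base-sensitive epoxy alcohol, enamide and enone are left alone.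

**Compound list**

1 | meso-2,4-dimethylglutaric anhydride, (3R,5S)-3,5-dimethyloxane-2,6-dione | C[C@H]1C[C@@H](C)C(=O)OC1=O | starting material
2 | meso-(2R,4S)-2,4-dimethylpentane-1,5-diol | OC[C@H](C)C[C@H](C)CO | intermediate
3 | (2S,4R)-5-hydroxy-2,4-dimethylpentyl acetate | OC[C@H](C)C[C@H](C)COC(C)=O | intermediate
4 | (2S,4R)-2,4-dimethyl-5-oxopentyl acetate | O=C[C@H](C)C[C@H](C)COC(C)=O | intermediate
5 | (2S,4R)-2,4,6-trimethylhept-5-en-1-yl acetate | CC(C)=C[C@H](C)C[C@H](C)COC(C)=O | intermediate
6 | (2S,4R)-2,4,6-trimethylhept-5-en-1-ol | CC(C)=C[C@H](C)C[C@H](C)CO | intermediate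
7 | (2S,4R)-2,4,6-trimethylhept-5-enal | CC(C)=C[C@H](C)C[C@H](C)C=O | intermediate
8 | methyl (2E,4S,6R)-4,6,8-trimethylnona-2,7-dienoate | CC(C)=C[C@H](C)C[C@H](C)/C=C/C(=O)OC | intermediate
9 | (2E,4S,6R)-4,6,8-trimethylnona-2,7-dienoic acid | CC(C)=C[C@H](C)C[C@H](C)/C=C/C(=O)O | intermediate
10 | S-phenyl-L-cysteine, (2R)-2-amino-3-(phenylsulfanyl)propanoic acid | N[C@@H](CSc1ccccc1)C(=O)O | starting material
11 | (2R)-2-amino-3-(benzenesulfonyl)propanoic acid | N[C@@H](CS(=O)(=O)c1ccccc1)C(=O)O | intermediate
12 | (2E,4S,6R)-4,6,8-trimethylnona-2,7-dienoic 2-methylpropyl carbonic anhydride (mixed anhydride of 9) | CC(C)=C[C@H](C)C[C@H](C)/C=C/C(=O)OC(=O)OCC(C)C | intermediate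
13 | (2R)-3-(benzenesulfonyl)-2-{[(2E,4S,6R)-4,6,8-trimethylnona-2,7-dienoyl]amino}propanoic acid (fragment A) | CC(C)=C[C@H](C)C[C@H](C)/C=C/C(=O)N[C@@H](CS(=O)(=O)c1ccccc1)C(=O)O | intermediate
14 | methyl 6-chloro-6-oxohexanoate | COC(=O)CCCCC(Cl)=O | starting material
15 | bis(trimethylsilyl)acetylene | C[Si](C)(C)C#C[Si](C)(C)C | starting material
16 | methyl 6-oxo-8-(trimethylsilyl)oct-7-ynoate | COC(=O)CCCCC(=O)C#C[Si](C)(C)C | intermediate
17 | methyl (6S)-6-hydroxy-8-(trimethylsilyl)oct-7-ynoate | COC(=O)CCCC[C@H](O)C#C[Si](C)(C)C | intermediate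
18 | methyl (6S,7Z)-6-hydroxy-8-(trimethylsilyl)oct-7-enoate | COC(=O)CCCC[C@H](O)/C=C\[Si](C)(C)C | intermediate
19 | methyl (6S)-6-hydroxy-6-[(2R,3S)-3-(trimethylsilyl)oxiran-2-yl]hexanoate | COC(=O)CCCC[C@H](O)[C@H]1O[C@H]1[Si](C)(C)C | intermediate
20 | methyl 6-oxo-6-[(2R,3S)-3-(trimethylsilyl)oxiran-2-yl]hexanoate (fragment B) | COC(=O)CCCCC(=O)[C@H]1O[C@H]1[Si](C)(C)C | intermediate
21 | trilithio salt of 13 (lithium carboxylate, N-lithio amide, lithiated α-sulfonyl carbon; alanine centre R) | CC(C)=C[C@H](C)C[C@H](C)/C=C/C(=O)N([Li])[C@@H](C([Li])S(=O)(=O)c1ccccc1)C(=O)O[Li] | intermediate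
22 | lithium alkoxide from addition of 21 to the ketone of 20 (oxirane as in 20, new C–O bond on the face that becomes trans to the oxirane oxygen, α-sulfonyl carbon unassigned) | CC(C)=C[C@H](C)C[C@H](C)/C=C/C(=O)N([Li])[C@@H](C(S(=O)(=O)c1ccccc1)[C@@](O[Li])(CCCCC(=O)OC)[C@H]1O[C@H]1[Si](C)(C)C)C(=O)O[Li] | intermediate
23 | oxiranyllithium formed from 22 by silyl shift to oxygen (lithium in the place of silicon, cis to the chain) | CC(C)=C[C@H](C)C[C@H](C)/C=C/C(=O)N([Li])[C@@H](C(S(=O)(=O)c1ccccc1)[C@@](O[Si](C)(C)C)(CCCCC(=O)OC)[C@H]1O[C@H]1[Li])C(=O)O[Li] | intermediate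
24 | methyl 5-[(1S,2R,6R)-3-(benzenesulfonyl)-5-oxo-4-{[(2E,4S,6R)-4,6,8-trimethylnona-2,7-dienoyl]amino}-2-[(trimethylsilyl)oxy]-7-oxabicyclo[4.1.0]heptan-2-yl]pentanoate (epimers at C3 and C4) | CC(C)=C[C@H](C)C[C@H](C)/C=C/C(=O)NC1C(S(=O)(=O)c2ccccc2)[C@@](O[Si](C)(C)C)(CCCCC(=O)OC)[C@H]2O[C@H]2C1=O | intermediate
25 | methyl 5-[(1S,2S,6R)-5-oxo-4-{[(2E,4S,6R)-4,6,8-trimethylnona-2,7-dienoyl]amino}-2-[(trimethylsilyl)oxy]-7-oxabicyclo[4.1.0]hept-3-en-2-yl]pentanoate | CC(C)=C[C@H](C)C[C@H](C)/C=C/C(=O)NC1=C[C@@](O[Si](C)(C)C)(CCCCC(=O)OC)[C@H]2O[C@H]2C1=O | intermediate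
26 | methyl 5-[(1S,2S,6R)-2-hydroxy-5-oxo-4-{[(2E,4S,6R)-4,6,8-trimethylnona-2,7-dienoyl]amino}-7-oxabicyclo[4.1.0]hept-3-en-2-yl]pentanoate | CC(C)=C[C@H](C)C[C@H](C)/C=C/C(=O)NC1=C[C@@](O)(CCCCC(=O)OC)[C@H]2O[C@H]2C1=O | intermediate
27 | 5-[(1S,2S,6R)-2-hydroxy-5-oxo-4-{[(2E,4S,6R)-4,6,8-trimethylnona-2,7-dienoyl]amino}-7-oxabicyclo[4.1.0]hept-3-en-2-yl]pentanoic acid (CNP0110221.3) | CC(C)=C[C@H](C)C[C@H](C)/C=C/C(=O)NC1=C[C@@](O)(CCCCC(=O)O)[C@H]2O[C@H]2C1=O | target

**Step count**

Total step count: 18. Longest linear sequence: 12 steps (steps 1 to 8, 10, 16, 17, 18).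

**Steps most likely to fail**

1. Step 16 (Proposed new method). The lithium alkoxide 22 may not take up silicon from the oxirane carbon, so that it persists or reverts to 21 and 20 by retro-addition and the hydroxy acid lactonises on work-up. Alternatively, the released oxiranyl carbanion may be protonated before it reaches the carboxylate. The fallback makes the same carbanion by tin–lithium exchange, each stage being known chemistry; it sets out from 17 and comes back at 26.
   - K2CO3 in MeOH removes the alkyne silyl group to give methyl (6S)-6-hydroxyoct-7-ynoate F1.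
   - ZrCl4-catalysed anti-hydrostannation with Bu3SnH gives methyl (6S,7Z)-6-hydroxy-8-(tributylstannyl)oct-7-enoate F2.
   - Buffered mCPBA gives the threo epoxide methyl (6S)-6-hydroxy-6-[(2R,3S)-3-(tributylstannyl)oxiran-2-yl]hexanoate F3, and Dess–Martin oxidation gives methyl 6-oxo-6-[(2R,3S)-3-(tributylstannyl)oxiran-2-yl]hexanoate F4.
   - Addition of 21 to F4 at −78 °C gives the stannyl trilithio alkoxide F5.
   - n-BuLi at −100 °C then effects tin–lithium exchange to the alkoxide-bearing oxiranyllithium F6, which closes onto the carboxylate (Parham-type cycliacylation). Acetic acid quench gives the hydroxy β-sulfonyl ketone methyl 5-[(1S,2R,6R)-3-(benzenesulfonyl)-2-hydroxy-5-oxo-4-{[(2E,4S,6R)-4,6,8-trimethylnona-2,7-dienoyl]amino}-7-oxabicyclo[4.1.0]heptan-2-yl]pentanoate F7.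
   - DBU eliminates benzenesulfinate to give 26.

2. Step 14. The peracid may attack both alkene faces; the erythro isomer leads to the enantiomeric oxirane after step 15 and erodes enantiopurity. 3-Chlorobenzoic acid may also open or desilylate the epoxysilane. The fallback changes the oxygen transfer from a hydrogen-bond-directed peracid to a metal-alkoxide-templated hydroperoxide. It sets out from 18 and comes back at 19: Ti(OiPr)4 and t-BuOOH in CH2Cl2 at −20 °C, in which the titanium-bound Z-allylic alkoxide delivers the peroxide to the same face under acid-free conditions. It makes no compound outside the list (entry F0).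

3. Step 18. During ester cleavage the free C2 hydroxyl may migrate the oxirane (Payne-type rearrangement), the epoxy ketone may open, or the esterase may not turn the substrate over. The fallback inverts the order of the last two steps so that the carbinol stays silylated while the ester is cleaved. It sets out from 25 and comes back at 27: Me3SnOH in 1,2-dichloroethane at 60 °C gives 5-[(1S,2S,6R)-5-oxo-4-{[(2E,4S,6R)-4,6,8-trimethylnona-2,7-dienoyl]amino}-2-[(trimethylsilyl)oxy]-7-oxabicyclo[4.1.0]hept-3-en-2-yl]pentanoic acid F8, and AcOH/THF/H2O then removes the silyl ether.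

**Further compounds**

F1 | step 16 | methyl (6S)-6-hydroxyoct-7-ynoate | COC(=O)CCCC[C@H](O)C#C
F2 | step 16 | methyl (6S,7Z)-6-hydroxy-8-(tributylstannyl)oct-7-enoate | COC(=O)CCCC[C@H](O)/C=C\[Sn](CCCC)(CCCC)CCCC
F3 | step 16 | methyl (6S)-6-hydroxy-6-[(2R,3S)-3-(tributylstannyl)oxiran-2-yl]hexanoate | COC(=O)CCCC[C@H](O)[C@H]1O[C@H]1[Sn](CCCC)(CCCC)CCCC
F4 | step 16 | methyl 6-oxo-6-[(2R,3S)-3-(tributylstannyl)oxiran-2-yl]hexanoate | COC(=O)CCCCC(=O)[C@H]1O[C@H]1[Sn](CCCC)(CCCC)CCCC
F5 | step 16 | trilithio alkoxide from addition of 21 to the ketone of F4 | CC(C)=C[C@H](C)C[C@H](C)/C=C/C(=O)N([Li])[C@@H](C(S(=O)(=O)c1ccccc1)[C@@](O[Li])(CCCCC(=O)OC)[C@H]1O[C@H]1[Sn](CCCC)(CCCC)CCCC)C(=O)O[Li]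
F6 | step 16 | tetralithio oxiranyllithium from F5 after tin–lithium exchange | CC(C)=C[C@H](C)C[C@H](C)/C=C/C(=O)N([Li])[C@@H](C(S(=O)(=O)c1ccccc1)[C@@](O[Li])(CCCCC(=O)OC)[C@H]1O[C@H]1[Li])C(=O)O[Li]
F7 | step 16 | methyl 5-[(1S,2R,6R)-3-(benzenesulfonyl)-2-hydroxy-5-oxo-4-{[(2E,4S,6R)-4,6,8-trimethylnona-2,7-dienoyl]amino}-7-oxabicyclo[4.1.0]heptan-2-yl]pentanoate (epimers at C3 and C4) | CC(C)=C[C@H](C)C[C@H](C)/C=C/C(=O)NC1C(S(=O)(=O)c2ccccc2)[C@@](O)(CCCCC(=O)OC)[C@H]2O[C@H]2C1=O
F0 | step 14 | none | none
F8 | step 18 | 5-[(1S,2S,6R)-5-oxo-4-{[(2E,4S,6R)-4,6,8-trimethylnona-2,7-dienoyl]amino}-2-[(trimethylsilyl)oxy]-7-oxabicyclo[4.1.0]hept-3-en-2-yl]pentanoic acid | CC(C)=C[C@H](C)C[C@H](C)/C=C/C(=O)NC1=C[C@@](O[Si](C)(C)C)(CCCCC(=O)O)[C@H]2O[C@H]2C1=O
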